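**Retrosynthetic overview**

1. Lettering: the upper 4-arylisoflavan has chroman rings A/C and aryl ring B (2-hydroxy-4,5-dimethoxyphenyl). The lower isoflavan has chroman rings A′/C′ and aryl ring B′, the central arene that also carries C4 of ring C.
2. Pyran ring C′ is cut at O1′–C2′ and C3′–C4′ into a ring-A′ ortho-quinone methide and a ring-B′ arylacetaldehyde, joined under enamine catalysis. This is possible because O1′, C8a′, C4a′ and the unsubstituted C4′H2 form an o-hydroxybenzyl unit on a resorcinol ring whose O7′ is para to C4a′, while C2′–C3′ with ring B′ on C3′ is an arylacetaldehyde (C2′ at lactol level, returned to CH2 afterwards).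
3. The C4–ring B′ bond is a Friedel–Crafts disconnection to a cis-isoflavan-4-ol and an allyl-bearing resorcinol diether (allyl = masked CH2CHO). C3 is set by asymmetric transfer hydrogenation of an isoflavone with dynamic kinetic resolution and relayed to C4 (trans).
4. Ring C comes from a 2′-hydroxychalcone by oxidative 1,2-aryl shift. Order: ring C (step 3), C4–B′ bond (step 7), ring C′ (step 11), then removal of four benzyl ethers.

Key step: step 11

Assumption: the sense of induction of both catalysts is taken from the usual models (the (R,R)-ruthenium catalyst gives the (4R) benzylic alcohol; the (R)-prolinol silyl ether directs attack to the enamine face that gives (3′R)). If either ran the other way, the mirror-image catalyst would be used.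

**Route**

Step 1
Reactants: 1 2-hydroxy-4,5-dimethoxybenzaldehyde
Product: 2 2-(benzyloxy)-4,5-dimethoxybenzaldehyde
Conditions: BnBr, K2CO3, DMF, 60 °C
Reagents that add atoms: benzyl bromide BrCc1ccccc1
Why: Williamson etherification of the phenol installs the benzyl group that later keeps the ring-B oxygen from interfering and is removed by hydrogenolysis at the end.

Step 2
Reactants: 2 2-(benzyloxy)-4,5-dimethoxybenzaldehyde; 3 1-[4-(benzyloxy)-2-hydroxyphenyl]ethanone
Product: 4 (E)-1-[4-(benzyloxy)-2-hydroxyphenyl]-3-[2-(benzyloxy)-4,5-dimethoxyphenyl]prop-2-en-1-one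
Conditions: KOH, EtOH/H2O, rt
Reagents that add atoms: none
Why: Claisen–Schmidt aldol condensation of the acetophenone enolate with the non-enolisable aldehyde gives the thermodynamically favoured E-enone, the phenoxide of 3 being tolerated under excess hydroxide.

Step 3
Reactants: 4 (E)-1-[4-(benzyloxy)-2-hydroxyphenyl]-3-[2-(benzyloxy)-4,5-dimethoxyphenyl]prop-2-en-1-one
Product: 6 7-(benzyloxy)-3-[2-(benzyloxy)-4,5-dimethoxyphenyl]-4H-chromen-4-one, via rearranged dimethyl acetal 5 (not isolated)
Conditions: Tl(NO3)3·3H2O, MeOH/HC(OMe)3, rt; then 10% aq HCl, MeOH, reflux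
Reagents that add atoms: none
Why: Trivalent thallium adds to the enone double bond in methanol and the electron-rich ring-B aryl group undergoes a 1,2-shift with loss of monovalent thallium (oxidative chalcone-to-isoflavone rearrangement), after which acid closes the free phenol onto the acetal carbon and eliminates methanol to the chromone.

Step 4
Reactants: 6 7-(benzyloxy)-3-[2-(benzyloxy)-4,5-dimethoxyphenyl]-4H-chromen-4-one
Product: 8 cis-(3R,4R)-7-(benzyloxy)-3-[2-(benzyloxy)-4,5-dimethoxyphenyl]chroman-4-ol, via isoflavanone 7 (not isolated)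
Conditions: RuCl[(R,R)-TsDPEN](p-cymene) (2 mol%), HCO2H/Et3N (5:2), EtOAc, 40 °C
Reagents that add atoms: none
Why: Noyori asymmetric transfer hydrogenation first saturates the chromone C2–C3 bond and then reduces the ketone of 7 under dynamic kinetic resolution, because triethylamine keeps C3 epimerising while the (R,R)-catalyst reduces the (3R)-ketone faster and delivers hydride to the face that gives the cis alcohol, which should set C3 (and C4) as cis-(3R,4R).

Step 5
Reactants: 9 2-bromo-5-methoxyphenol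
Product: 10 2-(benzyloxy)-1-bromo-4-methoxybenzene
Conditions: BnBr, K2CO3, DMF, rt
Reagents that add atoms: benzyl bromide BrCc1ccccc1
Why: Williamson etherification protects the future ring-B′ phenol so that the later arylacetaldehyde cannot close onto it to a 2-hydroxydihydrobenzofuran or benzofuran.

Step 6
Reactants: 10 2-(benzyloxy)-1-bromo-4-methoxybenzene
Product: 11 1-allyl-2-(benzyloxy)-4-methoxybenzene
Conditions: allylB(pin), Pd(PPh3)4 (5 mol%), CsF, THF, reflux
Reagents that add atoms: allylboronic acid pinacol ester C=CCB1OC(C)(C)C(C)(C)O1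
Why: Suzuki–Miyaura allylation (oxidative addition of zerovalent palladium into the aryl bromide, fluoride-assisted transmetalation of the allyl group and reductive elimination) fixes the allyl group, a masked CH2CHO that tolerates the later acid step, at a defined ring position.

Step 7
Reactants: 8 cis-(3R,4R)-7-(benzyloxy)-3-[2-(benzyloxy)-4,5-dimethoxyphenyl]chroman-4-ol; 11 1-allyl-2-(benzyloxy)-4-methoxybenzene
Product: 12 trans-(3R,4S)-4-[5-allyl-4-(benzyloxy)-2-methoxyphenyl]-7-(benzyloxy)-3-[2-(benzyloxy)-4,5-dimethoxyphenyl]chroman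
Conditions: Sc(OTf)3 (10 mol%), 11 (4 equiv), 4 Å MS, CH2Cl2, −40 → 0 °C, slow addition of 8
Reagents that add atoms: none
Why: Sc(OTf)3 ionises the benzylic C4–OH to the cation stabilised by the para 7-benzyloxy group, and arene 11 attacks through its only unhindered doubly activated position (para to OBn, ortho to OMe) on the face opposite the neighbouring 3-aryl group, so that C4 is set trans to C3 by substrate control (Friedel–Crafts benzylation, as in the acid-induced coupling of flavan-4-ols and pterocarpans with phenolic nucleophiles).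

Step 8
Reactants: 12 trans-(3R,4S)-4-[5-allyl-4-(benzyloxy)-2-methoxyphenyl]-7-(benzyloxy)-3-[2-(benzyloxy)-4,5-dimethoxyphenyl]chroman
Product: 14 2-{2-(benzyloxy)-4-methoxy-5-[(3R,4S)-7-(benzyloxy)-3-[2-(benzyloxy)-4,5-dimethoxyphenyl]chroman-4-yl]phenyl}acetaldehyde, via vicinal diol 13 (not isolated)
Conditions: OsO4 (2 mol%), NaIO4, 2,6-lutidine, dioxane/H2O (3:1), rt; used without chromatography
Reagents that add atoms: osmium tetroxide O=[Os](=O)(=O)=O (oxygen donor, re-formed by sodium periodate [Na+].[O-]I(=O)(=O)=O)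
Why: Lemieux–Johnson oxidation, in which catalytic OsO4 dihydroxylates the terminal alkene and periodate cleaves diol 13 to the arylacetaldehyde, leaves benzyl ethers, electron-rich arenes and both stereocentres untouched.

Step 9
Reactants: 15 4-(benzyloxy)-2-hydroxybenzaldehyde
Product: 16 5-(benzyloxy)-2-(hydroxymethyl)phenol
Conditions: NaBH4, MeOH, 0 °C; neutral work-up, used crude
Reagents that add atoms: none
Why: Borohydride reduction of the salicylaldehyde carbonyl gives the benzylic alcohol, which is carried on at once because it ionises readily.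

Step 10
Reactants: 16 5-(benzyloxy)-2-(hydroxymethyl)phenol
Product: 17 5-(benzyloxy)-2-[(4-methylphenyl)sulfonylmethyl]phenol
Conditions: p-TolSO2Na (2 equiv), HCO2H/H2O, rt
Reagents that add atoms: sodium p-toluenesulfinate Cc1ccc(cc1)S(=O)[O-].[Na+]
Why: Acid-promoted ionisation of the ortho- and para-oxygenated benzylic alcohol and S-alkylation of the sulfinate (SN1-type sulfone formation) give a storable solid from which mild base can later release the ortho-quinone methide.

Step 11
Reactants: 14 2-{2-(benzyloxy)-4-methoxy-5-[(3R,4S)-7-(benzyloxy)-3-[2-(benzyloxy)-4,5-dimethoxyphenyl]chroman-4-yl]phenyl}acetaldehyde; 17 5-(benzyloxy)-2-[(4-methylphenyl)sulfonylmethyl]phenol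
Product: 20 (3R)-7-(benzyloxy)-3-{2-(benzyloxy)-4-methoxy-5-[(3R,4S)-7-(benzyloxy)-3-[2-(benzyloxy)-4,5-dimethoxyphenyl]chroman-4-yl]phenyl}chroman-2-ol (anomer mixture at C2), via ortho-quinone methide 18 (not isolated), via catalyst enamine 19 (not isolated)
Conditions: (R)-α,α-diphenylprolinol trimethylsilyl ether (20 mol%), Na2CO3 (solid), 17 (1.5 equiv), CH2Cl2, 0 °C → rt
Reagents that add atoms: none
Why: Solid Na2CO3 slowly eliminates p-toluenesulfinate from 17 to give ortho-quinone methide 18 while aldehyde 14 condenses with the (R)-prolinol silyl ether to E-enamine 19; the enamine carbon (future C3′) adds to the exocyclic methylene of 18 (future C4′), which re-aromatises ring A′ to a phenoxide, and this oxygen closes onto the iminium carbon (future C2′) before hydrolysis of the aminal releases lactol 20 and the catalyst. The closest known reaction type is the diarylprolinol silyl ether catalysed formal [4+2] annulation of enolisable aldehydes with ortho-quinone methides generated in situ from 2-(sulfonylmethyl)phenols, which gives chroman-2-ols. Ring C′ closes by conjugate addition followed by a 6-exo-trig attack of the phenoxide oxygen on the iminium ion, overall an inverse-electron-demand oxa-[4+2] mode. C3′ is the only new defined stereocentre and is set by the catalyst: the CPh2(OSiMe3) group blocks one face of the s-trans E-enamine, so the electrophile should add to the open face, which for the (R)-catalyst corresponds to (3′R), independent of the distant centres C3 and C4. The step needs C-alkylation by the enamine to outrun self-aldolisation of 14 and N-alkylation or oligomerisation of 18, and it needs the α-aryl centre to keep its configuration; the low stationary concentration of 18, the high nucleophilicity of the aryl-conjugated enamine, the benzyl ether on the ring-B′ oxygen and the immediate trapping of the product as the closed lactol should secure this.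

Step 12
Reactants: 20 (3R)-7-(benzyloxy)-3-{2-(benzyloxy)-4-methoxy-5-[(3R,4S)-7-(benzyloxy)-3-[2-(benzyloxy)-4,5-dimethoxyphenyl]chroman-4-yl]phenyl}chroman-2-ol
Product: 21 (3R)-7-(benzyloxy)-3-{2-(benzyloxy)-4-methoxy-5-[(3R,4S)-7-(benzyloxy)-3-[2-(benzyloxy)-4,5-dimethoxyphenyl]chroman-4-yl]phenyl}chroman
Conditions: Et3SiH, BF3·OEt2, CH2Cl2, −78 → −40 °C
Reagents that add atoms: none
Why: BF3·OEt2 ionises the lactol to the cyclic oxocarbenium ion, which triethylsilane should reduce at low temperature faster than it can lose the C3′ proton (ionic hydrogenation of a lactol), so that the O1′–C2′ bond, the C3′ configuration and the benzyl ethers are kept.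

Step 13
Reactants: 21 (3R)-7-(benzyloxy)-3-{2-(benzyloxy)-4-methoxy-5-[(3R,4S)-7-(benzyloxy)-3-[2-(benzyloxy)-4,5-dimethoxyphenyl]chroman-4-yl]phenyl}chroman
Product: 22 (3R,4S)-4-{4-hydroxy-5-[(3R)-7-hydroxychroman-3-yl]-2-methoxyphenyl}-3-(2-hydroxy-4,5-dimethoxyphenyl)chroman-7-ol (CNP0217096.1)
Conditions: H2 (1 atm), Pd/C, EtOAc/MeOH, rt
Reagents that add atoms: none
Why: Hydrogenolysis of the four benzyl aryl ethers over palladium leaves the alkyl aryl ether bonds of both chromans, the methyl ethers and all three stereocentres untouched and should deliver the target.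

**Compound list**

1 | 2-hydroxy-4,5-dimethoxybenzaldehyde | COc1cc(O)c(C=O)cc1OC | starting material
2 | 2-(benzyloxy)-4,5-dimethoxybenzaldehyde | COc1cc(OCc2ccccc2)c(C=O)cc1OC | intermediate
3 | 1-[4-(benzyloxy)-2-hydroxyphenyl]ethanone | CC(=O)c1ccc(OCc2ccccc2)cc1O | starting material
4 | (E)-1-[4-(benzyloxy)-2-hydroxyphenyl]-3-[2-(benzyloxy)-4,5-dimethoxyphenyl]prop-2-en-1-one | COc1cc(OCc2ccccc2)c(/C=C/C(=O)c2ccc(OCc3ccccc3)cc2O)cc1OC | intermediate
5 | 1-[4-(benzyloxy)-2-hydroxyphenyl]-2-[2-(benzyloxy)-4,5-dimethoxyphenyl]-3,3-dimethoxypropan-1-one (racemic, not isolated) | COc1cc(OCc2ccccc2)c(C(C(OC)OC)C(=O)c2ccc(OCc3ccccc3)cc2O)cc1OC | intermediate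
6 | 7-(benzyloxy)-3-[2-(benzyloxy)-4,5-dimethoxyphenyl]-4H-chromen-4-one | COc1cc(OCc2ccccc2)c(-c2coc3cc(OCc4ccccc4)ccc3c2=O)cc1OC | intermediate
7 | 7-(benzyloxy)-3-[2-(benzyloxy)-4,5-dimethoxyphenyl]chroman-4-one (C3 epimerising, not isolated) | COc1cc(OCc2ccccc2)c(C2COc3cc(OCc4ccccc4)ccc3C2=O)cc1OC | intermediate
8 | cis-(3R,4R)-7-(benzyloxy)-3-[2-(benzyloxy)-4,5-dimethoxyphenyl]chroman-4-ol | COc1cc(OCc2ccccc2)c([C@@H]2COc3cc(OCc4ccccc4)ccc3[C@@H]2O)cc1OC | intermediate
9 | 2-bromo-5-methoxyphenol | COc1ccc(Br)c(O)c1 | starting material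
10 | 2-(benzyloxy)-1-bromo-4-methoxybenzene | COc1ccc(Br)c(OCc2ccccc2)c1 | intermediate
11 | 1-allyl-2-(benzyloxy)-4-methoxybenzene | COc1ccc(CC=C)c(OCc2ccccc2)c1 | intermediate
12 | trans-(3R,4S)-4-[5-allyl-4-(benzyloxy)-2-methoxyphenyl]-7-(benzyloxy)-3-[2-(benzyloxy)-4,5-dimethoxyphenyl]chroman | COc1cc(OCc2ccccc2)c([C@@H]2COc3cc(OCc4ccccc4)ccc3[C@H]2c2cc(CC=C)c(OCc3ccccc3)cc2OC)cc1OC | intermediate
13 | 3-{2-(benzyloxy)-4-methoxy-5-[(3R,4S)-7-(benzyloxy)-3-[2-(benzyloxy)-4,5-dimethoxyphenyl]chroman-4-yl]phenyl}propane-1,2-diol (mixture at the carbinol carbon, not isolated) | COc1cc(OCc2ccccc2)c([C@@H]2COc3cc(OCc4ccccc4)ccc3[C@H]2c2cc(CC(O)CO)c(OCc3ccccc3)cc2OC)cc1OC | intermediate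
14 | 2-{2-(benzyloxy)-4-methoxy-5-[(3R,4S)-7-(benzyloxy)-3-[2-(benzyloxy)-4,5-dimethoxyphenyl]chroman-4-yl]phenyl}acetaldehyde | COc1cc(OCc2ccccc2)c([C@@H]2COc3cc(OCc4ccccc4)ccc3[C@H]2c2cc(CC=O)c(OCc3ccccc3)cc2OC)cc1OC | intermediate
15 | 4-(benzyloxy)-2-hydroxybenzaldehyde | O=Cc1ccc(OCc2ccccc2)cc1O | starting material
16 | 5-(benzyloxy)-2-(hydroxymethyl)phenol | OCc1ccc(OCc2ccccc2)cc1O | intermediate
17 | 5-(benzyloxy)-2-[(4-methylphenyl)sulfonylmethyl]phenol | Cc1ccc(cc1)S(=O)(=O)Cc1ccc(OCc2ccccc2)cc1O | intermediate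
18 | 3-(benzyloxy)-6-methylidenecyclohexa-2,4-dien-1-one (ortho-quinone methide, not isolated) | O=C1C=C(OCc2ccccc2)C=CC1=C | intermediate
19 | E-enamine of aldehyde 14 and the catalyst: (R)-2-[diphenyl(trimethylsilyloxy)methyl]-1-[(E)-2-arylvinyl]pyrrolidine, aryl = the ring-B′ aryl group of 14 (not isolated) | COc1cc(OCc2ccccc2)c([C@@H]2COc3cc(OCc4ccccc4)ccc3[C@H]2c2cc(/C=C/N3CCC[C@@H]3C(O[Si](C)(C)C)(c3ccccc3)c3ccccc3)c(OCc3ccccc3)cc2OC)cc1OC | intermediate
20 | (3R)-7-(benzyloxy)-3-{2-(benzyloxy)-4-methoxy-5-[(3R,4S)-7-(benzyloxy)-3-[2-(benzyloxy)-4,5-dimethoxyphenyl]chroman-4-yl]phenyl}chroman-2-ol (anomer mixture at C2) | COc1cc(OCc2ccccc2)c([C@@H]2COc3cc(OCc4ccccc4)ccc3[C@H]2c2cc([C@@H]3C(O)Oc4cc(OCc5ccccc5)ccc4C3)c(OCc3ccccc3)cc2OC)cc1OC | intermediate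
21 | (3R)-7-(benzyloxy)-3-{2-(benzyloxy)-4-methoxy-5-[(3R,4S)-7-(benzyloxy)-3-[2-(benzyloxy)-4,5-dimethoxyphenyl]chroman-4-yl]phenyl}chroman | COc1cc(OCc2ccccc2)c([C@@H]2COc3cc(OCc4ccccc4)ccc3[C@H]2c2cc([C@@H]3COc4cc(OCc5ccccc5)ccc4C3)c(OCc3ccccc3)cc2OC)cc1OC | intermediate
22 | (3R,4S)-4-{4-hydroxy-5-[(3R)-7-hydroxychroman-3-yl]-2-methoxyphenyl}-3-(2-hydroxy-4,5-dimethoxyphenyl)chroman-7-ol | COc1cc(O)c([C@@H]2COc3cc(O)ccc3[C@H]2c2cc([C@@H]3COc4cc(O)ccc4C3)c(O)cc2OC)cc1OC | target

**Summary**

Total step count: 13. Longest linear sequence: 9 steps (steps 1, 2, 3, 4, 7, 8, 11, 12, 13).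

**Steps most likely to fail**

Step 11 (key step). The enamine may add with poor facial selectivity, or the α-aryl centre may epimerise through reversible opening of the lactol to the aldehyde while the amine is present; aldehyde 14 may also self-condense before the quinone methide is available. The fallback sets out from 14 and 17 and moves stereocontrol from C–C bond formation to a hydrogenation. The same annulation is run with achiral pyrrolidine and Na2CO3 to give the C3′-epimeric lactol F1. Dehydration with catalytic PPTS in toluene over 4 Å molecular sieves at 80 °C should give the 3-aryl-4H-chromene F2. Enantioselective hydrogenation of this cyclic enol ether with a chiral iridium phosphine–oxazoline complex of the [Ir(cod)(tBu-PHOX)]BArF type (ligand enantiomer chosen by screening; benzyl ethers are not cleaved) should set C3′, and the sequence comes back to the route at 21.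

Step 7. The benzylic cation may be lost by E1 elimination to the isoflav-3-ene, whose reprotonation would scramble C3, and the cation may alkylate ring A of 8 or of 12 instead of 11 (oligomerisation). The fallback builds the trans-3,4-diarylchroman by a second amine-catalysed quinone methide annulation, setting out from 2, 11 and 15. Wittig reaction of 2 with the ylide from (methoxymethyl)triphenylphosphonium chloride and KOtBu gives the enol ether F3, and aqueous HCl in THF hydrolyses it to the arylacetaldehyde F4. Bromination of 11 with NBS in MeCN gives the aryl bromide F5; bromine–lithium exchange (n-BuLi, THF, −78 °C) and addition to the sodium phenoxide of 15 give the diarylmethanol F6; p-TolSO2Na in HCO2H converts it into the sulfone F7. Annulation of F4 with F7 under (R)-α,α-diphenylprolinol trimethylsilyl ether and Na2CO3 should give the trans-lactol F8, with C3 set by the catalyst and C4 by the anti-selectivity of this annulation. Reduction with Et3SiH and BF3·OEt2 comes back to the route at 12.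

Step 12. The oxocarbenium ion may lose the C3′ proton reversibly to the 4H-chromene and so epimerise C3′, and the Lewis acid may ionise the C4–ring B′ bond (retro-Friedel–Crafts). The fallback sets out from 20 and avoids the cation. NaBH4 in MeOH at 0 °C reduces the open hydroxy-aldehyde tautomer to the phenol–primary alcohol F9. Mitsunobu ring closure (PPh3, DIAD, THF, 0 °C) on its only free phenol re-forms ring C′ and comes back to the route at 21.

**Further compounds**

F1 | step 11 | 7-(benzyloxy)-3-{2-(benzyloxy)-4-methoxy-5-[(3R,4S)-7-(benzyloxy)-3-[2-(benzyloxy)-4,5-dimethoxyphenyl]chroman-4-yl]phenyl}chroman-2-ol, mixture of epimers at C3′ and C2′ | COc1cc(OCc2ccccc2)c([C@@H]2COc3cc(OCc4ccccc4)ccc3[C@H]2c2cc(C3C(O)Oc4cc(OCc5ccccc5)ccc4C3)c(OCc3ccccc3)cc2OC)cc1OC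
F2 | step 11 | 7-(benzyloxy)-3-{2-(benzyloxy)-4-methoxy-5-[(3R,4S)-7-(benzyloxy)-3-[2-(benzyloxy)-4,5-dimethoxyphenyl]chroman-4-yl]phenyl}-4H-chromene | COc1cc(OCc2ccccc2)c([C@@H]2COc3cc(OCc4ccccc4)ccc3[C@H]2c2cc(C3=COc4cc(OCc5ccccc5)ccc4C3)c(OCc3ccccc3)cc2OC)cc1OC
F3 | step 7 | 1-(benzyloxy)-4,5-dimethoxy-2-(2-methoxyvinyl)benzene (E/Z mixture) | COC=Cc1cc(OC)c(OC)cc1OCc1ccccc1
F4 | step 7 | 2-[2-(benzyloxy)-4,5-dimethoxyphenyl]acetaldehyde | O=CCc1cc(OC)c(OC)cc1OCc1ccccc1
F5 | step 7 | 1-allyl-2-(benzyloxy)-5-bromo-4-methoxybenzene | COc1cc(OCc2ccccc2)c(CC=C)cc1Br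
F6 | step 7 | 2-{[5-allyl-4-(benzyloxy)-2-methoxyphenyl](hydroxy)methyl}-5-(benzyloxy)phenol (racemic) | COc1cc(OCc2ccccc2)c(CC=C)cc1C(O)c1ccc(OCc2ccccc2)cc1O
F7 | step 7 | 2-{[5-allyl-4-(benzyloxy)-2-methoxyphenyl][(4-methylphenyl)sulfonyl]methyl}-5-(benzyloxy)phenol (racemic) | COc1cc(OCc2ccccc2)c(CC=C)cc1C(c1ccc(OCc2ccccc2)cc1O)S(=O)(=O)c1ccc(C)cc1
F8 | step 7 | trans-(3R,4S)-4-[5-allyl-4-(benzyloxy)-2-methoxyphenyl]-7-(benzyloxy)-3-[2-(benzyloxy)-4,5-dimethoxyphenyl]chroman-2-ol (anomer mixture at C2) | COc1cc(OCc2ccccc2)c([C@@H]2C(O)Oc3cc(OCc4ccccc4)ccc3[C@H]2c2cc(CC=C)c(OCc3ccccc3)cc2OC)cc1OC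
F9 | step 12 | 5-(benzyloxy)-2-[(2R)-2-{2-(benzyloxy)-4-methoxy-5-[(3R,4S)-7-(benzyloxy)-3-[2-(benzyloxy)-4,5-dimethoxyphenyl]chroman-4-yl]phenyl}-3-hydroxypropyl]phenol | COc1cc(OCc2ccccc2)c([C@@H]2COc3cc(OCc4ccccc4)ccc3[C@H]2c2cc([C@@H](Cc3ccc(OCc4ccccc4)cc3O)CO)c(OCc3ccccc3)cc2OC)cc1OC
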